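**Remark (assumption):** The target has no stereogenic centre. The exocyclic C7=C bond carries two 4‑oxygenated rings that exchange roles by proton tautomerism, and no biaryl axis is specified as fixed. The compound is therefore treated as achiral, and no step has to set or keep a configuration.

**Locants used throughout (target):** Ring B is the central benzene, C1–C6.
- C1 bears the methide carbon C7, which is doubly bonded to ring A (cyclohexa‑2,5‑dienone) and singly bonded to ring A′ (4‑hydroxyphenyl).
- C2 bears ring C (2,4‑dihydroxyphenyl, attached through C1′, hydroxyls on C2′ and C4′).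
- C3 and C4 are CH.
- C5 bears CH2OH.
- C6 bears C≡C–ring D (4‑hydroxyphenyl).

## Analysis of the target

Selaginellin F consists of five six‑membered carbocycles, none fused. Ring B is a benzene with four different carbon substituents on adjacent atoms (C5, C6, C1, C2); only C3 and C4 carry hydrogen. There is no stereocentre, but C7 is a very crowded triaryl carbon, because C1 is flanked by ring C on C2 and by the arylethynyl group on C6. The sensitive groups are the fuchsone‑type quinone methide (electrophilic at C7), six free hydroxyls, and an alkyne that lies next to the CH2OH on C5 and next to C7. The hydroxyl O2′ lies in a 1,6‑relationship to C7 (O2′–C2′–C1′–C2–C1–C7), so ring closure to a 6H‑benzo[c]chromene is always possible. The difficulty is the fixed order of four substituents on ring B: the usual answer is a pre‑made tetrasubstituted arene and cross‑couplings at doubly flanked positions.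

Two features of this structure are exploited:
- The O2′/C7 relationship is a latent six‑membered lactone, once C7 is at the carboxyl oxidation level.
- With that lactone as tether, ring B divides into a buta‑1,3‑diyne (C2–C3–C4–C5) and an alkyne (C1≡C6) that still carries a second alkyne. The arylethynyl group on C6 is then the unreacted half of a 1,3‑diyne, and C3/C4 are the two carbons of an aryne.

## Retrosynthetic reasoning

**22 to 20.** The C7=ring A double bond and all free hydroxyls are traced back to the tertiary carbinol 20. In 20, C7 is sp3 and carries OH, rings A and A′ are two identical 4‑(methoxymethoxy)phenyl groups, the para oxygens of rings C and D are MOM ethers, and the hydroxymethyl oxygen is a TBS ether. The cut is made here because every protecting group is acid‑labile and the carbinol ionises under the same acid. One operation therefore has to unmask six hydroxyls and form the quinone methide by loss of a phenolic proton.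

**20 to 16 and 17.** Both C7–aryl bonds are cut together. C7 returns to the carboxyl level and is esterified by O2′, which gives the lactone 16, a 6H‑benzo[c]chromen‑6‑one. The lactone is at once an activated ester for double arylation, the protecting group of O2′, and the tether needed for the next cut. In the forward direction two equivalents of aryllithium 18 (from bromide 17) add. The first opens the ring to keto phenoxide 19, the second gives the carbinol.

**16 to 14 (key disconnection).** Bonds C1–C2 and C5–C6 of ring B are cut and the hydrogens on C3 and C4 are removed. This leaves the tetrayne ester 14: an aryl‑bound 1,3‑diyne (C2 to C5, ending in the silyloxymethyl group) and a penta‑2,4‑diynoate whose α,β‑alkyne is C1≡C6. The cut is made here because the connectivity of the alkynes places all four ring B substituents without any prefunctionalised arene, and the tether fixes the orientation. The forward reaction has to form two C–C bonds, close the lactone and ring B, and pass through aryne 15, which must take two hydrogen atoms from a saturated hydrocarbon solvent.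

**14 to 8 and 13.** The ester bond C7–O2′ is cut. This gives the phenol 8 and the diynoic acid 13, which are joined by carbodiimide esterification.

**8 to 7 and 5.** The bond C1′–C2 (aryl–sp) is cut. The iodophenol 7 comes from phenol 6 by iodination para to the MOM ether. The terminal diyne 5 comes from the bis‑silyl diyne 1 by exchange of one silyl group for a hydroxymethyl group (3), silylation (4) and removal of the second C‑silyl group.

**13 to 11 and 12.** The sp–sp bond between the two alkynes of the acid is cut. Bromoalkyne 11 (from aldehyde 9 through dibromoalkene 10) is coupled with propiolic acid 12. Acid 12 supplies C7, C1 and C6 of the target.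

## Alternatives that were turned down

**Alternative 1:** the textbook route. Ring B is taken as a ready benzene, and the bonds C2–C1′ (Suzuki), C6–C(sp) (Sonogashira) and both C7–aryl bonds are made one after another. The forward key step is the double addition of aryllithium 18 to the benzoate A2, which would come from the dihalobenzoate A1 (iodide at target C2, bromide at target C6). It was turned down for these reasons:
- A1 carries four different adjacent substituents and would itself need several steps of directed functionalisation.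
- Both couplings occur ortho to the ester, each with a second ortho neighbour.
- O2′ needs its own protecting group and does no constructive work.
- Every ring B substituent costs one or two linear steps, so the count ends well above twelve, and no step simplifies the problem.

**Alternative 2:** a [2+2+2] cyclotrimerisation. Bonds C1–C2, C3–C4 and C5–C6 are cut. The forward key step is a Rh(I)‑catalysed cycloaddition of the ester‑tethered 1,7‑diyne A3 with the propargyl silyl ether A4, which would give 16 directly. It was turned down for these reasons: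
- The silyloxymethyl carbon of A4 must bond to C6, the crowded diyne terminus that bears the arylethynyl group. Insertion into the metallacycle places the substituent of a terminal alkyne away from that terminus, so the regioisomer A5 (CH2OSi on C4) is expected to predominate.
- The metal can also engage the second alkyne of the diynoate or trimerise A4.
- A regioisomer separation would sit at the centre of the route.

**Alternative 3:** triarylmethane dye logic. Both C7–aryl bonds are cut at the aldehyde level. The forward key step is an acid‑mediated double Friedel–Crafts condensation of aldehyde A6 with phenol A7 to the leuco triarylmethane A8, followed by dehydrogenation to 22. It was turned down for these reasons: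
- An o‑alkynylbenzaldehyde under acid cyclises through the carbonyl oxygen onto the alkyne (isobenzopyrylium formation).
- A7 reacts at ortho as well as para positions.
- The benzylic cation is intercepted by O2′.
- Oxidation of A8 next to a free resorcinol ring would not be selective.
- A6 still needs the whole textbook assembly of ring B.

Key step: step 10

## Route

**Step 1**
Reactants: 1 1,4‑bis(trimethylsilyl)buta‑1,3‑diyne
Product: 3 5‑(trimethylsilyl)penta‑2,4‑diyn‑1‑ol, via lithium butadiynide 2 (not isolated)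
Conditions: MeLi·LiBr (1.05 equiv), THF, −78 °C → rt; then (CH2O)n, 0 °C → rt; NH4Cl (aq)
Reagents that add atoms: paraformaldehyde (as formaldehyde), C=O
Why: MeLi cleaves one C(sp)–Si bond only, because the resulting acetylide is deactivated toward a second attack; the acetylide then adds to formaldehyde (1,2‑addition).

**Step 2**
Reactants: 3 5‑(trimethylsilyl)penta‑2,4‑diyn‑1‑ol
Product: 4 tert‑butyl(dimethyl){[5‑(trimethylsilyl)penta‑2,4‑diyn‑1‑yl]oxy}silane
Conditions: TBSCl, imidazole, CH2Cl2, 0 °C → rt
Reagents that add atoms: tert‑butyldimethylsilyl chloride, CC(C)(C)[Si](C)(C)Cl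
Why: Standard silylation of a primary alcohol; the TBS ether later keeps the oxygen from adding to the aryne and from being acylated.

**Step 3**
Reactants: 4 tert‑butyl(dimethyl){[5‑(trimethylsilyl)penta‑2,4‑diyn‑1‑yl]oxy}silane
Product: 5 tert‑butyl(dimethyl)(penta‑2,4‑diyn‑1‑yloxy)silane
Conditions: K2CO3 (cat.), MeOH/THF, 0 °C; extractive work‑up, kept as a cold solution and used at once
Reagents that add atoms: none
Why: Base‑catalysed protodesilylation of the C(sp)–SiMe3 bond; the primary TBS ether should be stable under these conditions, and the terminal diyne is not concentrated because such compounds decompose neat.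

**Step 4**
Reactants: 6 3‑(methoxymethoxy)phenol
Product: 7 2‑iodo‑5‑(methoxymethoxy)phenol
Conditions: I2 (1.0 equiv), NaHCO3, THF/H2O, 0 °C
Reagents that add atoms: iodine, II
Why: Electrophilic iodination of the phenoxide; the position ortho to OH and para to the MOM ether is doubly activated and unhindered, as in the iodination of 3‑alkoxyphenols.

**Step 5**
Reactants: 7 2‑iodo‑5‑(methoxymethoxy)phenol and 5 tert‑butyl(dimethyl)(penta‑2,4‑diyn‑1‑yloxy)silane
Product: 8 2‑(5‑{[tert‑butyl(dimethyl)silyl]oxy}penta‑1,3‑diyn‑1‑yl)‑5‑(methoxymethoxy)phenol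
Conditions: PdCl2(PPh3)2 (cat.), CuI (cat.), Et3N, THF, degassed, rt
Reagents that add atoms: none
Why: Sonogashira coupling; oxidative addition of the aryl iodide is fast at room temperature, so the free phenol can be carried and the 5‑endo cyclisation to a benzofuran, which needs heat, should stay slow.

**Step 6**
Reactants: 9 4‑(methoxymethoxy)benzaldehyde
Product: 10 1‑(2,2‑dibromoethenyl)‑4‑(methoxymethoxy)benzene
Conditions: CBr4, PPh3, Et3N, CH2Cl2, 0 °C
Reagents that add atoms: carbon tetrabromide, BrC(Br)(Br)Br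
Why: Corey–Fuchs dibromo‑olefination (Wittig reaction of Ph3P=CBr2); triethylamine buffers the medium for the MOM ether.

**Step 7**
Reactants: 10 1‑(2,2‑dibromoethenyl)‑4‑(methoxymethoxy)benzene
Product: 11 1‑(bromoethynyl)‑4‑(methoxymethoxy)benzene
Conditions: DBU (2 equiv), DMSO, 15 °C → rt
Reagents that add atoms: none
Why: Anti‑dehydrobromination of an aryl 1,1‑dibromoalkene by an amidine base stops at the 1‑bromoalkyne.

**Step 8**
Reactants: 11 1‑(bromoethynyl)‑4‑(methoxymethoxy)benzene and 12 prop‑2‑ynoic acid
Product: 13 5‑[4‑(methoxymethoxy)phenyl]penta‑2,4‑diynoic acid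
Conditions: CuCl (cat.), NH2OH·HCl (cat.), n‑BuNH2 (aq)/MeOH, 0 °C; then cold citric acid to pH 3–4
Reagents that add atoms: none
Why: Cadiot–Chodkiewicz coupling of the copper acetylide of the propiolate with the bromoalkyne, the classical access to penta‑2,4‑diynoic acids; hydroxylamine keeps copper in the +1 state, and the mild acidification spares the MOM ether.

**Step 9**
Reactants: 8 2‑(5‑{[tert‑butyl(dimethyl)silyl]oxy}penta‑1,3‑diyn‑1‑yl)‑5‑(methoxymethoxy)phenol and 13 5‑[4‑(methoxymethoxy)phenyl]penta‑2,4‑diynoic acid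
Product: 14 2‑(5‑{[tert‑butyl(dimethyl)silyl]oxy}penta‑1,3‑diyn‑1‑yl)‑5‑(methoxymethoxy)phenyl 5‑[4‑(methoxymethoxy)phenyl]penta‑2,4‑diynoate
Conditions: DCC (1.1 equiv), DMAP (5 mol %), CH2Cl2, −10 → 0 °C; cold work‑up
Reagents that add atoms: none
Why: Steglich esterification, the usual way to aryl and propargyl alkynoates; low temperature and little DMAP should keep conjugate addition to the diynoate in the background.

**Step 10**
Reactants: 14 2‑(5‑{[tert‑butyl(dimethyl)silyl]oxy}penta‑1,3‑diyn‑1‑yl)‑5‑(methoxymethoxy)phenyl 5‑[4‑(methoxymethoxy)phenyl]penta‑2,4‑diynoate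
Product: 16 8‑({[tert‑butyl(dimethyl)silyl]oxy}methyl)‑3‑(methoxymethoxy)‑7‑{[4‑(methoxymethoxy)phenyl]ethynyl}‑6H‑benzo[c]chromen‑6‑one, via aryne 15 (not isolated)
Conditions: cyclooctane (solvent, 0.01 M), 130 °C, sealed tube, Ar
Reagents that add atoms: none
Why: This is a hexadehydro‑Diels–Alder cycloisomerisation followed by hydrogenation of the aryne: the aryl‑bound 1,3‑diyne (C2≡C3–C4≡C5) is the four‑carbon partner and the ester‑conjugated alkyne (C1≡C6) the two‑carbon partner, held by the four‑atom tether C1′–C2′–O–C7(=O). The closest known reaction type is the thermal cycloisomerisation of ester‑tethered and o‑phenylene‑tethered triynes and tetraynes to benzynes, which are reduced in situ by double hydrogen‑atom transfer from a cycloalkane. Bond C1–C2 forms first and closes the six‑membered lactone ring by exo‑dig attack at both alkynes (the s‑cis ester rotamer is populated at this temperature); bond C5–C6 then closes ring B in the [4+2] sense and leaves aryne 15 with its formal triple bond at C3–C4. Cyclooctane, present as solvent, delivers two hydrogen atoms to C3 and C4 and becomes cyclooctene. No stereocentre is formed. The step needs the acid‑derived diyne to react only through C1≡C6: the tether brings only C1 and C2 into bonding distance, and the second bond is expected at C5, which carries a small CH2OSi group, and not at the aryl‑bearing alkyne terminus, where ring D would lose conjugation and crowd C3. The step also needs the aryne to find no internal trap: the silyl ether oxygen on the C5 methylene could reach C4 only through a four‑membered ring, so the solvent should win, and high dilution suppresses capture of the aryne by a second molecule of 14.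

**Step 11**
Reactants: 16 8‑({[tert‑butyl(dimethyl)silyl]oxy}methyl)‑3‑(methoxymethoxy)‑7‑{[4‑(methoxymethoxy)phenyl]ethynyl}‑6H‑benzo[c]chromen‑6‑one and 17 1‑bromo‑4‑(methoxymethoxy)benzene
Product: 20 {4‑({[tert‑butyl(dimethyl)silyl]oxy}methyl)‑2′‑hydroxy‑4′‑(methoxymethoxy)‑3‑{[4‑(methoxymethoxy)phenyl]ethynyl}biphenyl‑2‑yl}bis[4‑(methoxymethoxy)phenyl]methanol, via aryllithium 18 (not isolated), via keto phenoxide 19 (not isolated)
Conditions: 17 (3.3 equiv), n‑BuLi (3.2 equiv), THF, −78 °C; then 16, −78 → 0 °C; NH4Cl (aq), no acid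
Reagents that add atoms: none
Why: Bromine–lithium exchange gives 18; its addition to the lactone carbonyl is followed by loss of the O2′ aryloxide to give ketone 19, and a second addition gives the carbinol. The same double addition of organometallics to benzo[c]chromen‑6‑ones is the classical entry to 6,6‑disubstituted benzochromenes, and MOM and TBS ethers and the alkyne are inert to aryllithiums at low temperature.

**Step 12**
Reactants: 20 {4‑({[tert‑butyl(dimethyl)silyl]oxy}methyl)‑2′‑hydroxy‑4′‑(methoxymethoxy)‑3‑{[4‑(methoxymethoxy)phenyl]ethynyl}biphenyl‑2‑yl}bis[4‑(methoxymethoxy)phenyl]methanol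
Product: 22 selaginellin F, via deprotected carbinol 21 (not isolated)
Conditions: HCl (1.25 M in MeOH), THF, 0 °C → rt; then NaHCO3 (aq) to pH 6–7
Reagents that add atoms: none
Why: Acid‑catalysed acetal exchange removes the four MOM groups (methanol traps the methoxymethyl cation, so the electron‑rich rings are not alkylated) and cleaves the TBS ether. The bis(4‑hydroxyphenyl)carbinol then ionises at C7 and loses a phenolic proton to give the quinone methide, as in fuchsone and benzaurin formation; the push–pull conjugation of the open form should hold it against addition of O2′ to C7.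

## Compound list

1 | 1,4‑bis(trimethylsilyl)buta‑1,3‑diyne | C[Si](C)(C)C#CC#C[Si](C)(C)C | starting material
2 | lithium 4‑(trimethylsilyl)buta‑1,3‑diyn‑1‑ide | [Li]C#CC#C[Si](C)(C)C | intermediate
3 | 5‑(trimethylsilyl)penta‑2,4‑diyn‑1‑ol | C[Si](C)(C)C#CC#CCO | intermediate
4 | tert‑butyl(dimethyl){[5‑(trimethylsilyl)penta‑2,4‑diyn‑1‑yl]oxy}silane | C[Si](C)(C)C#CC#CCO[Si](C)(C)C(C)(C)C | intermediate
5 | tert‑butyl(dimethyl)(penta‑2,4‑diyn‑1‑yloxy)silane | C#CC#CCO[Si](C)(C)C(C)(C)C | intermediate
6 | 3‑(methoxymethoxy)phenol | COCOc1cccc(O)c1 | starting material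
7 | 2‑iodo‑5‑(methoxymethoxy)phenol | COCOc1ccc(I)c(O)c1 | intermediate
8 | 2‑(5‑{[tert‑butyl(dimethyl)silyl]oxy}penta‑1,3‑diyn‑1‑yl)‑5‑(methoxymethoxy)phenol | COCOc1ccc(C#CC#CCO[Si](C)(C)C(C)(C)C)c(O)c1 | intermediate
9 | 4‑(methoxymethoxy)benzaldehyde | COCOc1ccc(C=O)cc1 | starting material
10 | 1‑(2,2‑dibromoethenyl)‑4‑(methoxymethoxy)benzene | COCOc1ccc(C=C(Br)Br)cc1 | intermediate
11 | 1‑(bromoethynyl)‑4‑(methoxymethoxy)benzene | COCOc1ccc(C#CBr)cc1 | intermediate
12 | prop‑2‑ynoic acid (propiolic acid) | C#CC(=O)O | starting material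
13 | 5‑[4‑(methoxymethoxy)phenyl]penta‑2,4‑diynoic acid | COCOc1ccc(C#CC#CC(=O)O)cc1 | intermediate
14 | 2‑(5‑{[tert‑butyl(dimethyl)silyl]oxy}penta‑1,3‑diyn‑1‑yl)‑5‑(methoxymethoxy)phenyl 5‑[4‑(methoxymethoxy)phenyl]penta‑2,4‑diynoate | COCOc1ccc(C#CC#CC(=O)Oc2cc(OCOC)ccc2C#CC#CCO[Si](C)(C)C(C)(C)C)cc1 | intermediate
15 | 8‑({[tert‑butyl(dimethyl)silyl]oxy}methyl)‑3‑(methoxymethoxy)‑7‑{[4‑(methoxymethoxy)phenyl]ethynyl}‑9,10‑didehydro‑6H‑benzo[c]chromen‑6‑one (aryne) | COCOc1ccc2c(c1)OC(=O)C1=C2C#CC(CO[Si](C)(C)C(C)(C)C)=C1C#Cc1ccc(OCOC)cc1 | intermediate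
16 | 8‑({[tert‑butyl(dimethyl)silyl]oxy}methyl)‑3‑(methoxymethoxy)‑7‑{[4‑(methoxymethoxy)phenyl]ethynyl}‑6H‑benzo[c]chromen‑6‑one | COCOc1ccc2-c3ccc(CO[Si](C)(C)C(C)(C)C)c(C#Cc4ccc(OCOC)cc4)c3C(=O)Oc2c1 | intermediate
17 | 1‑bromo‑4‑(methoxymethoxy)benzene | COCOc1ccc(Br)cc1 | starting material
18 | [4‑(methoxymethoxy)phenyl]lithium | [Li]c1ccc(OCOC)cc1 | intermediate
19 | lithium 2‑{4‑({[tert‑butyl(dimethyl)silyl]oxy}methyl)‑2‑[4‑(methoxymethoxy)benzoyl]‑3‑{[4‑(methoxymethoxy)phenyl]ethynyl}phenyl}‑5‑(methoxymethoxy)phenolate | COCOc1ccc(-c2ccc(CO[Si](C)(C)C(C)(C)C)c(C#Cc3ccc(OCOC)cc3)c2C(=O)c2ccc(OCOC)cc2)c(O[Li])c1 | intermediate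
20 | {4‑({[tert‑butyl(dimethyl)silyl]oxy}methyl)‑2′‑hydroxy‑4′‑(methoxymethoxy)‑3‑{[4‑(methoxymethoxy)phenyl]ethynyl}biphenyl‑2‑yl}bis[4‑(methoxymethoxy)phenyl]methanol | COCOc1ccc(-c2ccc(CO[Si](C)(C)C(C)(C)C)c(C#Cc3ccc(OCOC)cc3)c2C(O)(c2ccc(OCOC)cc2)c2ccc(OCOC)cc2)c(O)c1 | intermediate
21 | 2‑[bis(4‑hydroxyphenyl)(hydroxy)methyl]‑4‑(hydroxymethyl)‑3‑[(4‑hydroxyphenyl)ethynyl]biphenyl‑2′,4′‑diol | Oc1ccc(-c2ccc(CO)c(C#Cc3ccc(O)cc3)c2C(O)(c2ccc(O)cc2)c2ccc(O)cc2)c(O)c1 | intermediate
22 | selaginellin F | O=C1C=CC(=C(c2ccc(O)cc2)c2c(-c3ccc(O)cc3O)ccc(CO)c2C#Cc2ccc(O)cc2)C=C1 | target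

## Step count and risk

Total step count: 12. Longest linear sequence: 8 steps (steps 1, 2, 3, 5, 9, 10, 11, 12).

**Step 10 (key step).** The aryne may be consumed by a second substrate molecule or by an ether oxygen faster than it takes up two hydrogens. The four‑atom ester tether may also demand a temperature at which the diynoate decomposes. A third risk, ring closure through the acid‑derived diyne, is answered by the fallback under step 9.

The fallback avoids the aryne altogether and takes both ring hydrogens from the substrate. It sets out from 7 and 13 and returns at 16. Commercial (E)‑pent‑2‑en‑4‑yn‑1‑ol would be silylated to (E)‑tert‑butyl(dimethyl)(pent‑2‑en‑4‑yn‑1‑yloxy)silane F1. Sonogashira coupling of F1 with 7 would give 2‑[(3E)‑5‑{[tert‑butyl(dimethyl)silyl]oxy}pent‑3‑en‑1‑yn‑1‑yl]‑5‑(methoxymethoxy)phenol F2. Esterification of F2 with 13 as in step 9 would give the enyne ester 2‑[(3E)‑5‑{[tert‑butyl(dimethyl)silyl]oxy}pent‑3‑en‑1‑yn‑1‑yl]‑5‑(methoxymethoxy)phenyl 5‑[4‑(methoxymethoxy)phenyl]penta‑2,4‑diynoate F3. Heating F3 (1,2‑dichlorobenzene, about 180 °C, with a hindered phenol as proton shuttle) should bring about the intramolecular enyne–alkyne [4+2] cycloaddition (tetradehydro‑Diels–Alder). The cycloadduct would aromatise by shift of the hydrogen on C5 to C3 and give 16 directly.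

**Step 9.** On activation the diynoic acid may lose CO2 or oligomerise. The phenol or DMAP may also add to the activated diynoate in a conjugate manner in place of acyl transfer.

The fallback carries a simpler acyl unit through the ring formation and introduces the ring D alkyne afterwards by cross‑coupling. It sets out from 8, 10 and 12 and returns at 16. Acid 12 would be brominated (NBS, AgNO3 cat., acetone) to 3‑bromoprop‑2‑ynoic acid F4. Coupling of F4 with 8 (DCC, 0 °C) would give 2‑(5‑{[tert‑butyl(dimethyl)silyl]oxy}penta‑1,3‑diyn‑1‑yl)‑5‑(methoxymethoxy)phenyl 3‑bromoprop‑2‑ynoate F5. Heating F5 in cyclooctane as in step 10 should give 7‑bromo‑8‑({[tert‑butyl(dimethyl)silyl]oxy}methyl)‑3‑(methoxymethoxy)‑6H‑benzo[c]chromen‑6‑one F6. Dibromoalkene 10 with n‑BuLi (2 equiv, −78 °C, then water) would give 1‑ethynyl‑4‑(methoxymethoxy)benzene F7. Sonogashira coupling of F6 with F7 (Pd/Cu, Et3N) would give 16. Because F5 contains only one diyne, this sequence also removes the question of which diyne enters the cycloaddition.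

**Step 5.** The o‑alkynylphenol may cycloisomerise (5‑endo‑dig) to a benzofuran under Pd/Cu/amine, and the terminal diyne may homocouple oxidatively.

The fallback masks the phenol during the coupling. It sets out from 7 and 5 and returns at 8. Acetylation of 7 (Ac2O, pyridine) would give 2‑iodo‑5‑(methoxymethoxy)phenyl acetate F8. Sonogashira coupling of F8 with 5 would give 2‑(5‑{[tert‑butyl(dimethyl)silyl]oxy}penta‑1,3‑diyn‑1‑yl)‑5‑(methoxymethoxy)phenyl acetate F9. Ammonolysis of F9 (NH3 in MeOH, 0 °C, metal‑free) would release 8 just before esterification.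

**Step 12.** Under acid the C7 cation may be captured by O2′ in a six‑membered oxa‑cyclisation, which would give the ring‑closed, colourless isomer in place of the quinone methide.

The fallback accepts this closure and reopens the ring under base. It sets out from 20 and returns at 22. The acid treatment would be run to completion to give 8‑(hydroxymethyl)‑6,6‑bis(4‑hydroxyphenyl)‑7‑[(4‑hydroxyphenyl)ethynyl]‑6H‑benzo[c]chromen‑3‑ol F10. Treatment of F10 with K2CO3 in aqueous MeOH at 0 °C should expel the O2′ aryloxide from C7 by a phenoxide‑driven 1,6‑elimination, the phenolphthalein‑type ring opening. Buffered protonation of the delocalised anion at pH 6–7 in the cold would then give 22 under kinetic control.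

**Step 11.** The addition may stop after the first aryl group, because the carbonyl of 19 is flanked by two ortho substituents and the tetrahedral intermediate may persist as a cyclic hemiketal alkoxide.

The fallback is a stepwise arylation with the phenol capped. It sets out from 16 and 17 and returns at 22. One equivalent of 18 at −78 °C with a cold quench would give [3‑({[tert‑butyl(dimethyl)silyl]oxy}methyl)‑6‑[2‑hydroxy‑4‑(methoxymethoxy)phenyl]‑2‑{[4‑(methoxymethoxy)phenyl]ethynyl}phenyl][4‑(methoxymethoxy)phenyl]methanone F11. Treatment with MOMCl and i‑Pr2NEt would cap O2′ and give the ketone [6‑[2,4‑bis(methoxymethoxy)phenyl]‑3‑({[tert‑butyl(dimethyl)silyl]oxy}methyl)‑2‑{[4‑(methoxymethoxy)phenyl]ethynyl}phenyl][4‑(methoxymethoxy)phenyl]methanone F12. The arylcerium reagent made from 18 and CeCl3 would add to F12 to give {6‑[2,4‑bis(methoxymethoxy)phenyl]‑3‑({[tert‑butyl(dimethyl)silyl]oxy}methyl)‑2‑{[4‑(methoxymethoxy)phenyl]ethynyl}phenyl}bis[4‑(methoxymethoxy)phenyl]methanol F13. The acid conditions of step 12 would convert F13 into 22.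

## Further compounds

F1 | step 10 | (E)‑tert‑butyl(dimethyl)(pent‑2‑en‑4‑yn‑1‑yloxy)silane | C#C/C=C/CO[Si](C)(C)C(C)(C)C
F2 | step 10 | 2‑[(3E)‑5‑{[tert‑butyl(dimethyl)silyl]oxy}pent‑3‑en‑1‑yn‑1‑yl]‑5‑(methoxymethoxy)phenol | COCOc1ccc(C#C/C=C/CO[Si](C)(C)C(C)(C)C)c(O)c1
F3 | step 10 | 2‑[(3E)‑5‑{[tert‑butyl(dimethyl)silyl]oxy}pent‑3‑en‑1‑yn‑1‑yl]‑5‑(methoxymethoxy)phenyl 5‑[4‑(methoxymethoxy)phenyl]penta‑2,4‑diynoate | COCOc1ccc(C#CC#CC(=O)Oc2cc(OCOC)ccc2C#C/C=C/CO[Si](C)(C)C(C)(C)C)cc1
F4 | step 9 | 3‑bromoprop‑2‑ynoic acid | OC(=O)C#CBr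
F5 | step 9 | 2‑(5‑{[tert‑butyl(dimethyl)silyl]oxy}penta‑1,3‑diyn‑1‑yl)‑5‑(methoxymethoxy)phenyl 3‑bromoprop‑2‑ynoate | COCOc1ccc(C#CC#CCO[Si](C)(C)C(C)(C)C)c(OC(=O)C#CBr)c1
F6 | step 9 | 7‑bromo‑8‑({[tert‑butyl(dimethyl)silyl]oxy}methyl)‑3‑(methoxymethoxy)‑6H‑benzo[c]chromen‑6‑one | COCOc1ccc2-c3ccc(CO[Si](C)(C)C(C)(C)C)c(Br)c3C(=O)Oc2c1
F7 | step 9 | 1‑ethynyl‑4‑(methoxymethoxy)benzene | C#Cc1ccc(OCOC)cc1
F8 | step 5 | 2‑iodo‑5‑(methoxymethoxy)phenyl acetate | CC(=O)Oc1cc(OCOC)ccc1I
F9 | step 5 | 2‑(5‑{[tert‑butyl(dimethyl)silyl]oxy}penta‑1,3‑diyn‑1‑yl)‑5‑(methoxymethoxy)phenyl acetate | CC(=O)Oc1cc(OCOC)ccc1C#CC#CCO[Si](C)(C)C(C)(C)C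
F10 | step 12 | 8‑(hydroxymethyl)‑6,6‑bis(4‑hydroxyphenyl)‑7‑[(4‑hydroxyphenyl)ethynyl]‑6H‑benzo[c]chromen‑3‑ol | Oc1ccc2-c3ccc(CO)c(C#Cc4ccc(O)cc4)c3C(c3ccc(O)cc3)(c3ccc(O)cc3)Oc2c1
F11 | step 11 | [3‑({[tert‑butyl(dimethyl)silyl]oxy}methyl)‑6‑[2‑hydroxy‑4‑(methoxymethoxy)phenyl]‑2‑{[4‑(methoxymethoxy)phenyl]ethynyl}phenyl][4‑(methoxymethoxy)phenyl]methanone | COCOc1ccc(-c2ccc(CO[Si](C)(C)C(C)(C)C)c(C#Cc3ccc(OCOC)cc3)c2C(=O)c2ccc(OCOC)cc2)c(O)c1
F12 | step 11 | [6‑[2,4‑bis(methoxymethoxy)phenyl]‑3‑({[tert‑butyl(dimethyl)silyl]oxy}methyl)‑2‑{[4‑(methoxymethoxy)phenyl]ethynyl}phenyl][4‑(methoxymethoxy)phenyl]methanone | COCOc1ccc(-c2ccc(CO[Si](C)(C)C(C)(C)C)c(C#Cc3ccc(OCOC)cc3)c2C(=O)c2ccc(OCOC)cc2)c(OCOC)c1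
F13 | step 11 | {6‑[2,4‑bis(methoxymethoxy)phenyl]‑3‑({[tert‑butyl(dimethyl)silyl]oxy}methyl)‑2‑{[4‑(methoxymethoxy)phenyl]ethynyl}phenyl}bis[4‑(methoxymethoxy)phenyl]methanol | COCOc1ccc(-c2ccc(CO[Si](C)(C)C(C)(C)C)c(C#Cc3ccc(OCOC)cc3)c2C(O)(c2ccc(OCOC)cc2)c2ccc(OCOC)cc2)c(OCOC)c1
A1 | alternative 1 | methyl 2‑bromo‑3‑({[tert‑butyl(dimethyl)silyl]oxy}methyl)‑6‑iodobenzoate | COC(=O)c1c(I)ccc(CO[Si](C)(C)C(C)(C)C)c1Br
A2 | alternative 1 | methyl 6‑[2,4‑bis(methoxymethoxy)phenyl]‑3‑({[tert‑butyl(dimethyl)silyl]oxy}methyl)‑2‑{[4‑(methoxymethoxy)phenyl]ethynyl}benzoate | COC(=O)c1c(-c2ccc(OCOC)cc2OCOC)ccc(CO[Si](C)(C)C(C)(C)C)c1C#Cc1ccc(OCOC)cc1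
A3 | alternative 2 | 2‑ethynyl‑5‑(methoxymethoxy)phenyl 5‑[4‑(methoxymethoxy)phenyl]penta‑2,4‑diynoate | C#Cc1ccc(OCOC)cc1OC(=O)C#CC#Cc1ccc(OCOC)cc1
A4 | alternative 2 | tert‑butyl(dimethyl)(prop‑2‑yn‑1‑yloxy)silane | C#CCO[Si](C)(C)C(C)(C)C
A5 | alternative 2 | 9‑({[tert‑butyl(dimethyl)silyl]oxy}methyl)‑3‑(methoxymethoxy)‑7‑{[4‑(methoxymethoxy)phenyl]ethynyl}‑6H‑benzo[c]chromen‑6‑one | COCOc1ccc2-c3cc(CO[Si](C)(C)C(C)(C)C)cc(C#Cc4ccc(OCOC)cc4)c3C(=O)Oc2c1
A6 | alternative 3 | 6‑[2,4‑bis(methoxymethoxy)phenyl]‑3‑({[tert‑butyl(dimethyl)silyl]oxy}methyl)‑2‑{[4‑(methoxymethoxy)phenyl]ethynyl}benzaldehyde | O=Cc1c(-c2ccc(OCOC)cc2OCOC)ccc(CO[Si](C)(C)C(C)(C)C)c1C#Cc1ccc(OCOC)cc1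
A7 | alternative 3 | phenol | Oc1ccccc1
A8 | alternative 3 | 2‑[bis(4‑hydroxyphenyl)methyl]‑4‑(hydroxymethyl)‑3‑[(4‑hydroxyphenyl)ethynyl]biphenyl‑2′,4′‑diol | Oc1ccc(C(c2ccc(O)cc2)c2c(-c3ccc(O)cc3O)ccc(CO)c2C#Cc2ccc(O)cc2)cc1
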